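The route rests on disconnecting the C2–C1' bond between ring B and ring C. C2, the lone stereocentre, sits β to the C4 carbonyl of ring C, so in a chromone it is the terminus of a C2=C3–C4=O acceptor. A rhodium–chiral diene catalyst adds the ring B arylboronic acid there, forming the C2–C1' bond and the (2S) centre in one operation without forming a ring. The precursors are 5,7-bis(MOM)-6-prenylchromone, built from phloroglucinol through a symmetric 4-prenylphenol that fixes the prenyl group at C6, and 3-geranyl-4-(MOM)phenylboronic acid from 2,4-dibromophenol. Methanolic acid then removes the three MOM groups.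

Key step: step 12

Remark: the face selectivity of the diene ligand on chromones is assumed to follow its behaviour with cyclic enones; (S,S)-Ph-bod [(1S,4S)-2,5-diphenylbicyclo[2.2.2]octa-2,5-diene] is therefore written, and the antipodal ligand is to be used should a model arylation show the opposite sense.

Step 1
Reactants: 1 phloroglucinol
Product: 2 3,5-bis(methoxymethoxy)phenol
Conditions: MOMCl (2.0 equiv), i-Pr2NEt (2.2 equiv), DMF, 0 °C → rt
Reagents that add atoms: chloromethyl methyl ether, COCCl
Why: Statistical Williamson-type O-alkylation of three equivalent phenols with two equivalents of the chloromethyl ether should give the bis-ether as the main component, separable by chromatography from the mono- and tris-ethers.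

Step 2
Reactants: 2 3,5-bis(methoxymethoxy)phenol
Product: 3 triisopropyl[3,5-bis(methoxymethoxy)phenoxy]silane
Conditions: TIPSCl, imidazole, DMF, rt
Reagents that add atoms: chlorotriisopropylsilane, CC(C)[Si](Cl)(C(C)C)C(C)C
Why: Imidazole-mediated silylation of the single free phenol installs a bulky, poorly coordinating ether that keeps the base away from its two neighbouring ring positions in the next step.

Step 3
Reactants: 3 triisopropyl[3,5-bis(methoxymethoxy)phenoxy]silane; 4 prenyl bromide
Product: 6 triisopropyl[3,5-bis(methoxymethoxy)-4-(3-methylbut-2-en-1-yl)phenoxy]silane, via aryllithium 5 (not isolated)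
Conditions: n-BuLi, TMEDA, THF, 0 °C; CuBr·SMe2 (10 mol%), prenyl bromide, −78 °C → rt
Reagents that add atoms: none
Why: Directed ortho-metalation, in which n-BuLi is held by the two MOM acetal oxygens and removes the proton between them, followed by SN2 allylation at the primary carbon of prenyl bromide, should place the prenyl group on the symmetry axis of the ring.

Step 4
Reactants: 6 triisopropyl[3,5-bis(methoxymethoxy)-4-(3-methylbut-2-en-1-yl)phenoxy]silane
Product: 7 3,5-bis(methoxymethoxy)-4-(3-methylbut-2-en-1-yl)phenol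
Conditions: Bu4NF, THF, 0 °C; aq. NH4Cl
Reagents that add atoms: none
Why: Fluoride-induced desilylation should free the phenol without touching the acetals or the alkene, giving a phenol whose two ortho positions are equivalent by symmetry.

Step 5
Reactants: 7 3,5-bis(methoxymethoxy)-4-(3-methylbut-2-en-1-yl)phenol
Product: 8 2-[3,5-bis(methoxymethoxy)-4-(3-methylbut-2-en-1-yl)phenoxy]oxane (racemic THP ether)
Conditions: 3,4-dihydro-2H-pyran, PPTS (cat.), CH2Cl2, rt
Reagents that add atoms: 3,4-dihydro-2H-pyran, C1=COCCC1
Why: Acid-catalysed addition of the phenol to the enol ether (tetrahydropyranylation) gives an acetal that directs lithiation like a MOM group but is cleaved later by much weaker acid.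

Step 6
Reactants: 8 2-[3,5-bis(methoxymethoxy)-4-(3-methylbut-2-en-1-yl)phenoxy]oxane
Product: 11 1-[2,4-bis(methoxymethoxy)-3-(3-methylbut-2-en-1-yl)-6-(oxan-2-yloxy)phenyl]ethan-1-one, via aryllithium 9 (not isolated), via lithium hemiaminal 10 (not isolated)
Conditions: n-BuLi, TMEDA, THF, −20 → 0 °C; MeC(O)N(OMe)Me, −78 °C → rt; aq. NH4Cl
Reagents that add atoms: N-methoxy-N-methylacetamide, CC(=O)N(C)OC
Why: Directed ortho-metalation at the only remaining kind of ring C–H (both are equivalent and each is flanked by a THP and a MOM acetal oxygen) followed by Weinreb ketone synthesis, whose chelated tetrahedral adduct prevents over-addition, should give the methyl ketone.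

Step 7
Reactants: 11 1-[2,4-bis(methoxymethoxy)-3-(3-methylbut-2-en-1-yl)-6-(oxan-2-yloxy)phenyl]ethan-1-one
Product: 12 1-[6-hydroxy-2,4-bis(methoxymethoxy)-3-(3-methylbut-2-en-1-yl)phenyl]ethan-1-one
Conditions: PPTS (cat.), MeOH, rt
Reagents that add atoms: none
Why: Acid-catalysed acetal exchange with methanol cleaves the THP ether far faster than the aryl MOM ethers, and the freed phenol is stabilised by its hydrogen bond to the ketone.

Step 8
Reactants: 12 1-[6-hydroxy-2,4-bis(methoxymethoxy)-3-(3-methylbut-2-en-1-yl)phenyl]ethan-1-one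
Product: 14 5,7-bis(methoxymethoxy)-6-(3-methylbut-2-en-1-yl)-4H-chromen-4-one, via enaminone 13 (not isolated)
Conditions: Me2NCH(OMe)2, toluene, 95 °C; evaporate; TsOH·H2O (1.0 equiv), CH2Cl2, 0 °C → rt; aq. NaHCO3
Reagents that add atoms: N,N-dimethylformamide dimethyl acetal, COC(OC)N(C)C
Why: Condensation of the methyl ketone with the amide acetal and acid-promoted oxa-Michael closure with loss of dimethylamine (enaminone route to chromones) can use only the one unprotected oxygen, so the prenyl group ends at C6, while the liberated amine consumes the single equivalent of acid and protects the MOM ethers.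

Step 9
Reactants: 15 2,4-dibromophenol
Product: 16 2,4-dibromo-1-(methoxymethoxy)benzene
Conditions: MOMCl, i-Pr2NEt, CH2Cl2, 0 °C → rt
Reagents that add atoms: chloromethyl methyl ether, COCCl
Why: Williamson-type O-alkylation protects the phenol as an acetal whose oxygen then anchors the ortho-selective halogen–metal exchange.

Step 10
Reactants: 16 2,4-dibromo-1-(methoxymethoxy)benzene; 17 geranyl bromide
Product: 19 4-bromo-2-[(2E)-3,7-dimethylocta-2,6-dien-1-yl]-1-(methoxymethoxy)benzene, via aryllithium 18 (not isolated)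
Conditions: n-BuLi (1.0 equiv), Et2O, −78 °C; CuBr·SMe2 (10 mol%), geranyl bromide, THF, −78 °C → rt
Reagents that add atoms: none
Why: Bromine–lithium exchange is expected at the bromine ortho to the chelating MOM ether at low temperature, and copper-catalysed SN2 allylation at the primary carbon of geranyl bromide keeps the E alkene.

Step 11
Reactants: 19 4-bromo-2-[(2E)-3,7-dimethylocta-2,6-dien-1-yl]-1-(methoxymethoxy)benzene
Product: 22 {3-[(2E)-3,7-dimethylocta-2,6-dien-1-yl]-4-(methoxymethoxy)phenyl}boronic acid, via aryllithium 20 (not isolated), via lithium borate 21 (not isolated)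
Conditions: n-BuLi, THF, −78 °C; B(OiPr)3, −78 °C → rt; 1 M HCl to pH 5, 0 °C
Reagents that add atoms: triisopropyl borate, CC(C)OB(OC(C)C)OC(C)C; water, O
Why: A second bromine–lithium exchange, trapping as the borate ate complex and brief weakly acidic hydrolysis (lithiation–borylation) should give the boronic acid with the MOM acetal intact.

Step 12
Reactants: 14 5,7-bis(methoxymethoxy)-6-(3-methylbut-2-en-1-yl)-4H-chromen-4-one; 22 {3-[(2E)-3,7-dimethylocta-2,6-dien-1-yl]-4-(methoxymethoxy)phenyl}boronic acid
Product: 23 (2S)-2-{3-[(2E)-3,7-dimethylocta-2,6-dien-1-yl]-4-(methoxymethoxy)phenyl}-5,7-bis(methoxymethoxy)-6-(3-methylbut-2-en-1-yl)-2,3-dihydro-4H-chromen-4-one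
Conditions: [RhCl(C2H4)2]2 (2.5 mol%), (S,S)-Ph-bod (5.5 mol%), aq. KOH (10 mol%), 22 (2.5 equiv), toluene/H2O (10:1), 40 °C, argon
Reagents that add atoms: none
Why: The chloro-bridged rhodium–diene complex from [RhCl(C2H4)2]2 (ethylene is fully displaced, whereas a cyclooctadiene-based source would keep an achiral, highly active diene on the metal and give racemic background) is turned by hydroxide into the hydroxo complex of monovalent rhodium, which transmetalates with 22, inserts the C2=C3 bond of 14 and is released from the oxa-π-allyl enolate by water (Hayashi–Miyaura conjugate arylation, known for chromones with chiral dienes). Only the C2–C1' bond is made and no ring is formed or opened, so no mode of ring closure applies. The new stereocentre C2 is controlled by the C2-symmetric diene, which exposes one enantioface of C2=C3 to the migrating aryl group and should give (2S). The step needs chemoselectivity for the chromone over the three isolated trisubstituted alkenes, secured because only C2=C3 is activated by conjugation to C4=O and the alkenes neither displace the chelating diene nor insert. It also needs the flavanone to persist: with catalytic base and water present the enolate is protonated before ring C can open by retro-oxa-Michael reaction, and the fully MOM-protected 14 and 23 offer no phenoxide to trigger racemisation or a second arylation. The excess of 22 offsets protodeboronation of this electron-rich boronic acid.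

Step 13
Reactants: 23 (2S)-2-{3-[(2E)-3,7-dimethylocta-2,6-dien-1-yl]-4-(methoxymethoxy)phenyl}-5,7-bis(methoxymethoxy)-6-(3-methylbut-2-en-1-yl)-2,3-dihydro-4H-chromen-4-one
Product: 24 (2S)-2-{3-[(2E)-3,7-dimethylocta-2,6-dien-1-yl]-4-hydroxyphenyl}-5,7-dihydroxy-6-(3-methylbut-2-en-1-yl)-2,3-dihydro-4H-chromen-4-one
Conditions: 3 M aq. HCl/MeOH (1:5), 45 °C, stopped at full conversion
Reagents that add atoms: none
Why: Acid-catalysed acetal methanolysis removes the three aryl MOM ethers as dimethoxymethane, and at moderate temperature without base the trisubstituted alkenes should be protonated only slowly and C2 should not be epimerised through ring opening.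

Compound list
1 | phloroglucinol | Oc1cc(O)cc(O)c1 | starting material
2 | 3,5-bis(methoxymethoxy)phenol | COCOc1cc(O)cc(OCOC)c1 | intermediate
3 | triisopropyl[3,5-bis(methoxymethoxy)phenoxy]silane | COCOc1cc(O[Si](C(C)C)(C(C)C)C(C)C)cc(OCOC)c1 | intermediate
4 | prenyl bromide (1-bromo-3-methylbut-2-ene) | CC(C)=CCBr | starting material
5 | [2,6-bis(methoxymethoxy)-4-(triisopropylsilyloxy)phenyl]lithium | [Li]c1c(OCOC)cc(O[Si](C(C)C)(C(C)C)C(C)C)cc1OCOC | intermediate
6 | triisopropyl[3,5-bis(methoxymethoxy)-4-(3-methylbut-2-en-1-yl)phenoxy]silane | COCOc1cc(O[Si](C(C)C)(C(C)C)C(C)C)cc(OCOC)c1CC=C(C)C | intermediate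
7 | 3,5-bis(methoxymethoxy)-4-(3-methylbut-2-en-1-yl)phenol | COCOc1cc(O)cc(OCOC)c1CC=C(C)C | intermediate
8 | 2-[3,5-bis(methoxymethoxy)-4-(3-methylbut-2-en-1-yl)phenoxy]oxane (racemic) | COCOc1cc(OC2CCCCO2)cc(OCOC)c1CC=C(C)C | intermediate
9 | [2,4-bis(methoxymethoxy)-3-(3-methylbut-2-en-1-yl)-6-(oxan-2-yloxy)phenyl]lithium | [Li]c1c(OC2CCCCO2)cc(OCOC)c(CC=C(C)C)c1OCOC | intermediate
10 | lithium 1-aryl-1-[methoxy(methyl)amino]ethan-1-olate (Weinreb adduct of 9) | CC([O-])(N(C)OC)c1c(OC2CCCCO2)cc(OCOC)c(CC=C(C)C)c1OCOC.[Li+] | intermediate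
11 | 1-[2,4-bis(methoxymethoxy)-3-(3-methylbut-2-en-1-yl)-6-(oxan-2-yloxy)phenyl]ethan-1-one | CC(=O)c1c(OC2CCCCO2)cc(OCOC)c(CC=C(C)C)c1OCOC | intermediate
12 | 1-[6-hydroxy-2,4-bis(methoxymethoxy)-3-(3-methylbut-2-en-1-yl)phenyl]ethan-1-one | CC(=O)c1c(O)cc(OCOC)c(CC=C(C)C)c1OCOC | intermediate
13 | (E)-3-(dimethylamino)-1-[6-hydroxy-2,4-bis(methoxymethoxy)-3-(3-methylbut-2-en-1-yl)phenyl]prop-2-en-1-one | CN(C)/C=C/C(=O)c1c(O)cc(OCOC)c(CC=C(C)C)c1OCOC | intermediate
14 | 5,7-bis(methoxymethoxy)-6-(3-methylbut-2-en-1-yl)-4H-chromen-4-one | O=c1ccoc2cc(OCOC)c(CC=C(C)C)c(OCOC)c12 | intermediate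
15 | 2,4-dibromophenol | Oc1ccc(Br)cc1Br | starting material
16 | 2,4-dibromo-1-(methoxymethoxy)benzene | COCOc1ccc(Br)cc1Br | intermediate
17 | geranyl bromide [(2E)-1-bromo-3,7-dimethylocta-2,6-diene] | CC(C)=CCC/C(C)=C/CBr | starting material
18 | [5-bromo-2-(methoxymethoxy)phenyl]lithium | [Li]c1cc(Br)ccc1OCOC | intermediate
19 | 4-bromo-2-[(2E)-3,7-dimethylocta-2,6-dien-1-yl]-1-(methoxymethoxy)benzene | CC(C)=CCC/C(C)=C/Cc1cc(Br)ccc1OCOC | intermediate
20 | {3-[(2E)-3,7-dimethylocta-2,6-dien-1-yl]-4-(methoxymethoxy)phenyl}lithium | CC(C)=CCC/C(C)=C/Cc1cc([Li])ccc1OCOC | intermediate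
21 | lithium {3-[(2E)-3,7-dimethylocta-2,6-dien-1-yl]-4-(methoxymethoxy)phenyl}tri(propan-2-yloxy)borate | CC(C)=CCC/C(C)=C/Cc1cc([B-](OC(C)C)(OC(C)C)OC(C)C)ccc1OCOC.[Li+] | intermediate
22 | {3-[(2E)-3,7-dimethylocta-2,6-dien-1-yl]-4-(methoxymethoxy)phenyl}boronic acid | CC(C)=CCC/C(C)=C/Cc1cc(B(O)O)ccc1OCOC | intermediate
23 | (2S)-tri-O-MOM derivative of the target | CC(C)=CCC/C(C)=C/Cc1cc([C@@H]2CC(=O)c3c(cc(OCOC)c(CC=C(C)C)c3OCOC)O2)ccc1OCOC | intermediate
24 | (2S)-2-{3-[(2E)-3,7-dimethylocta-2,6-dien-1-yl]-4-hydroxyphenyl}-5,7-dihydroxy-6-(3-methylbut-2-en-1-yl)-2,3-dihydro-4H-chromen-4-one | CC(C)=CCC/C(C)=C/Cc1cc([C@@H]2CC(=O)c3c(cc(O)c(CC=C(C)C)c3O)O2)ccc1O | target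

Total step count: 13. Longest linear sequence: 10 steps (steps 1–8, 12, 13); the boronic acid branch is 3 steps (9–11).

Steps most likely to fail

Step 12. Insertion into the electron-rich 5,7-dioxygenated chromone may be slow, so that protodeboronation of the boronic acid wins, or the facial discrimination may be insufficient. The fallback sets out from 12 and 19 and returns at 23. Bromide 19 is lithiated again (n-BuLi, THF, −78 °C, giving 20) and formylated with DMF to 3-[(2E)-3,7-dimethylocta-2,6-dien-1-yl]-4-(methoxymethoxy)benzaldehyde F1. Claisen–Schmidt condensation of F1 with ketone 12 (KOH, EtOH, rt) should give the 2'-hydroxychalcone F2. NaOAc in refluxing EtOH closes ring C by oxa-Michael addition of the only free phenol, giving the racemic tri-MOM flavanone F3 with the prenyl group still at C6. Preparative chromatography on an amylose carbamate chiral stationary phase then separates 23 from the (2R)-antipode F4, which is re-equilibrated with base through F2 and recycled.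

Step 13. The freed phenols may add under acid catalysis to the neighbouring prenyl or geranyl double bonds (chroman formation), the geranyl chain may undergo cation–olefin cyclisation, or C2 may partly racemise. The fallback sets out from 23 and returns at 24 by a non-protic silyl-transfer cleavage. TMSOTf with 2,2'-bipyridyl in CH2Cl2 at 0 °C converts each aryl MOM ether into the aryl trimethylsilyl ether without free Brønsted acid, giving the tris(trimethylsilyl) ether of the target, F5. Work-up with water at rt hydrolyses the labile aryl silyl ethers to 24.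

Step 6. Proton transfer from the acetamide to the hindered aryllithium (enolisation, returning 8) or competing deprotonation at the benzylic–allylic CH2 of the prenyl group may undercut the acylation. The fallback sets out from 7 and returns at 12, bypassing 8–11. Magnesium-mediated ortho-formylation of the free phenol 7 (MgCl2, Et3N, paraformaldehyde, MeCN, reflux) should give 6-hydroxy-2,4-bis(methoxymethoxy)-3-(3-methylbut-2-en-1-yl)benzaldehyde F6, the two ortho positions being equivalent by symmetry. Excess MeMgBr (THF, 0 °C) adds to give the racemic carbinol 1-[6-hydroxy-2,4-bis(methoxymethoxy)-3-(3-methylbut-2-en-1-yl)phenyl]ethan-1-ol F7. MnO2 (CH2Cl2, rt) oxidises the benzylic alcohol to 12.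

Further compounds
F1 | step 12 | 3-[(2E)-3,7-dimethylocta-2,6-dien-1-yl]-4-(methoxymethoxy)benzaldehyde | CC(C)=CCC/C(C)=C/Cc1cc(C=O)ccc1OCOC
F2 | step 12 | (E)-3-{3-[(2E)-3,7-dimethylocta-2,6-dien-1-yl]-4-(methoxymethoxy)phenyl}-1-[6-hydroxy-2,4-bis(methoxymethoxy)-3-(3-methylbut-2-en-1-yl)phenyl]prop-2-en-1-one | CC(C)=CCC/C(C)=C/Cc1cc(/C=C/C(=O)c2c(O)cc(OCOC)c(CC=C(C)C)c2OCOC)ccc1OCOC
F3 | step 12 | racemic tri-O-MOM derivative of the target | CC(C)=CCC/C(C)=C/Cc1cc(C2CC(=O)c3c(cc(OCOC)c(CC=C(C)C)c3OCOC)O2)ccc1OCOC
F4 | step 12 | tri-O-MOM derivative of the target's (2R)-antipode | CC(C)=CCC/C(C)=C/Cc1cc([C@H]2CC(=O)c3c(cc(OCOC)c(CC=C(C)C)c3OCOC)O2)ccc1OCOC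
F5 | step 13 | (2S)-tris-O-(trimethylsilyl) derivative of the target | CC(C)=CCC/C(C)=C/Cc1cc([C@@H]2CC(=O)c3c(cc(O[Si](C)(C)C)c(CC=C(C)C)c3O[Si](C)(C)C)O2)ccc1O[Si](C)(C)C
F6 | step 6 | 6-hydroxy-2,4-bis(methoxymethoxy)-3-(3-methylbut-2-en-1-yl)benzaldehyde | O=Cc1c(O)cc(OCOC)c(CC=C(C)C)c1OCOC
F7 | step 6 | 1-[6-hydroxy-2,4-bis(methoxymethoxy)-3-(3-methylbut-2-en-1-yl)phenyl]ethan-1-ol (racemic) | CC(O)c1c(O)cc(OCOC)c(CC=C(C)C)c1OCOC
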